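## Retrosynthetic overview
1. A retro-[3,3] shift traces the biaryl bond (C4 of ring A, para to OH; C6 of ring B, ortho to OH) back to a C–O bond. The precursor is an ortho-quinol aryl ether with the phenolic O of ring B on C2 of dearomatised ring A.
2. That C–O bond is cut to two molecules of (S)-curcuphenol, joined on one trivalent iodine centre. Both halves and both stereocentres come from one monomer.
3. (S)-Curcuphenol ⇒ its methyl ether ⇒ aryl Grignard from 2-bromo-5-methylanisole + (R)-sulcatyl tosylate (SN2, inversion).
4. (R)-Sulcatol ⇒ enzymatic reduction of sulcatone, the only stereo-defining event.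
5. No ring is built. Both benzene rings are bought, and ring A is dearomatised and rearomatised in the last step.

Locants follow curcuphenol numbering: C1 = C–OH, C2 = carbon bearing the side chain, C5 = C–CH3. Ring A is the para-linked ring and ring B is the ortho-linked ring.

Assumption: the SMILES carries no axial descriptor, so the biaryl axis (ortho groups CH3, CH3, OH, H) is treated as undefined. Only the two (S) carbon centres are controlled.

## Route

Step 1
Reactants: 1 6-methylhept-5-en-2-one (sulcatone)
Product: 2 (R)-6-methylhept-5-en-2-ol ((R)-sulcatol)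
Conditions: Lactobacillus brevis alcohol dehydrogenase, NADP+ (cat.), i-PrOH (10 vol %), MgCl2 (1 mM), KH2PO4/K2HPO4 buffer pH 7, 30 °C
Reagents that add atoms: none
Why: Biocatalytic asymmetric ketone reduction (anti-Prelog alcohol dehydrogenase, isopropanol-coupled cofactor recycling) sends hydride to the si face of the methyl ketone, which should set the (R)-carbinol centre in >99% ee, and the isolated trisubstituted alkene is not a substrate.

Step 2
Reactants: 2 (R)-sulcatol
Product: 3 (R)-6-methylhept-5-en-2-yl 4-methylbenzenesulfonate ((R)-sulcatyl tosylate)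
Conditions: TsCl, Et3N, DMAP (cat.), CH2Cl2, 0 → 23 °C
Reagents that add atoms: p-toluenesulfonyl chloride (TsCl), Cc1ccc(cc1)S(=O)(=O)Cl
Why: O-Sulfonylation (tosylation) touches only the O–H bond, so the (R) configuration is retained and a leaving group suited to SN2 displacement is installed.

Step 3
Reactants: 3 (R)-sulcatyl tosylate; 4 2-bromo-5-methylanisole
Product: 6 (S)-curcuphenol methyl ether, via aryl Grignard reagent 5 (not isolated)
Conditions: 4, Mg, THF, 40 °C; then 3, CuI (10 mol %), TMEDA (20 mol %), LiOMe (1 equiv), THF, 0 → 23 °C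
Reagents that add atoms: none
Why: In this copper-catalysed Grignard–alkyl tosylate cross-coupling (Kumada type, SN2 at carbon) the arylcuprate formed from 5 attacks the secondary tosylate from the back side, so (R)-3 gives the (S)-benzylic stereocentre by inversion, while TMEDA/LiOMe hold back E2 elimination.

Step 4
Reactants: 6 (S)-curcuphenol methyl ether
Product: 7 (S)-(+)-curcuphenol
Conditions: NaSEt, DMF, 130 °C; aq. HCl work-up
Reagents that add atoms: none
Why: Nucleophilic aryl methyl ether cleavage (SN2 of ethanethiolate at the O–CH3 carbon) needs neither acid nor electrophile, so the alkene and the non-acidic benzylic stereocentre are untouched.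

Step 5
Reactants: 7 (S)-curcuphenol (two molecules; one becomes ring A, the other ring B)
Product: 11 (S,S)-2',6-dimethyl-3,5'-bis(6-methylhept-5-en-2-yl)biphenyl-2,4'-diol (target), via bis(aryloxy)phenyliodane 8 (not isolated), via ortho-quinol aryl ether 9 (not isolated), via bis-dienone 10 (not isolated)
Conditions: PhIO (0.5 equiv, finely ground), 4 Å MS, CH2Cl2, −20 → 23 °C
Reagents that add atoms: none
Why: Proposed new method: PhIO condenses with two ArOH (water goes to the sieves) to give the bis(aryloxy)-λ3-iodane 8, which holds no other ligand or free nucleophile, so trivalent iodine can only be reduced by inner-sphere ligand coupling; through a five-membered O–I–O–C1–C2 transition state the aryloxy oxygen of ring B is delivered to the alkyl-bearing, most electron-rich ortho carbon C2 of ring A and PhI leaves, forming the key C–O bond of 9 (closest known reaction types: the Wessely oxidation with Pb(OAc)4 and the hydroxylative phenol dearomatisation with the pentavalent iodine reagent 2-iodoxybenzoic acid, which deliver acetate or oxygen to the same carbon in the same way, whereas transfer of an aryloxide is new); 9 holds a weak tertiary, allylic, α-keto C–O bond inside the array C6(B)=C1(B)–O–C2(A)–C3(A)=C4(A), so an aromatic Claisen-type [3,3] shift (closest known: arylation of phenols through mixed quinone acetals and the quinol ether rearrangement of oxidative phenol coupling) moves ring B from O to C4 of ring A through its only free ortho carbon C6 to give 10, and two keto–enol tautomerisations make the sequence irreversible and give 11; no bond to either side-chain stereocentre is touched, so both stay (S).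

## Compound list
1 | 6-methylhept-5-en-2-one (sulcatone) | CC(C)=CCCC(C)=O | starting material
2 | (R)-6-methylhept-5-en-2-ol ((R)-sulcatol) | CC(C)=CCC[C@@H](C)O | intermediate
3 | (R)-6-methylhept-5-en-2-yl 4-methylbenzenesulfonate | CC(C)=CCC[C@@H](C)OS(=O)(=O)c1ccc(C)cc1 | intermediate
4 | 2-bromo-5-methylanisole (1-bromo-2-methoxy-4-methylbenzene) | COc1cc(C)ccc1Br | starting material
5 | (2-methoxy-4-methylphenyl)magnesium bromide (formed in the flask) | COc1cc(C)ccc1[Mg]Br | intermediate
6 | (S)-curcuphenol methyl ether, 2-[(2S)-6-methylhept-5-en-2-yl]-5-methylanisole | CC(C)=CCC[C@H](C)c1ccc(C)cc1OC | intermediate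
7 | (S)-(+)-curcuphenol, 5-methyl-2-[(2S)-6-methylhept-5-en-2-yl]phenol | CC(C)=CCC[C@H](C)c1ccc(C)cc1O | intermediate
8 | phenyl-λ3-iodanediyl bis[(S)-curcuphenolate], PhI(OAr)2 (formed in the flask) | CC(C)=CCC[C@H](C)c1ccc(C)cc1OI(c1ccccc1)Oc1cc(C)ccc1[C@@H](C)CCC=C(C)C | intermediate
9 | 3-methyl-6-[(2S)-6-methylhept-5-en-2-yl]-6-{5-methyl-2-[(2S)-6-methylhept-5-en-2-yl]phenoxy}cyclohexa-2,4-dien-1-one (formed in the flask; either configuration at the transient quaternary C6) | O=C1C=C(C)C=CC1(Oc2cc(C)ccc2[C@@H](C)CCC=C(C)C)[C@@H](C)CCC=C(C)C | intermediate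
10 | bis-dienone: ring A cyclohexa-2,5-dienone joined through its sp3 C4 to the sp3 C6 of ring B cyclohexa-2,4-dienone (formed in the flask; transient ring sp3 centres undefined) | O=C1C=C(C)C(C=C1[C@@H](C)CCC=C(C)C)C2C(C)=CC=C([C@@H](C)CCC=C(C)C)C2=O | intermediate
11 | 2',6-dimethyl-3,5'-bis[(2S)-6-methylhept-5-en-2-yl]-[1,1'-biphenyl]-2,4'-diol (CNP0290341.1) | CC(C)=CCC[C@H](C)c1cc(-c2c(C)ccc([C@@H](C)CCC=C(C)C)c2O)c(C)cc1O | target

## Step count and risks
Total steps: 5. Longest linear sequence: 5 (1 → 2 → 3 → 6 → 7 → 11).

**Step 5 (proposed new step, highest risk).**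
- Failure modes:
  - outer-sphere C–C coupling, or para C–O coupling to the diaryl ether;
  - loss of ArOH from 9 to an ortho-quinone methide, which would erase a stereocentre;
  - trapping of a free phenoxenium ion by the pendant alkene;
  - over-oxidation of 11.
- Mitigating point: O-delivery to the other ortho carbon (C6 of ring A) is also 1,3-related to C4. It can therefore funnel to the same 10 if the shift outruns tautomerisation.
- Fallback (known chemistry, regiocontrolled cross-coupling in place of oxidative dimerisation). It sets out from 7 and comes back at 11.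
  - One portion of 7 is protected with MOMCl/i-Pr2NEt to give curcuphenol MOM ether F1. Its only free ortho position (C6) is lithiated (s-BuLi, TMEDA, THF, −78 °C) and trapped with i-PrOBpin to give the C6 pinacol boronate F2.
  - A second portion of 7 is brominated para to the hydroxyl (NBS, 1.0 equiv, MeCN, −20 °C, where the phenol ring should outrun the alkene) to give 4-bromocurcuphenol F3.
  - Suzuki–Miyaura coupling of F2 and F3 (Pd(OAc)2, SPhos, K3PO4, toluene/H2O, 90 °C) gives the mono-MOM biaryl F4. Catalytic HCl in MeOH at 40 °C then frees 11.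

**Step 3.**
- Failure modes: E2 elimination of the secondary tosylate, sluggish transfer of the ortho-substituted aryl group, and partial loss of ee through a radical channel.
- Fallback (stereospecific boronate chemistry in place of SN2 displacement). It sets out from 2 and 5 and comes back at 6.
  - 2 is acylated without touching its C–O bond (n-BuLi, then 2,4,6-triisopropylbenzoyl chloride, THF) to give (R)-sulcatyl 2,4,6-triisopropylbenzoate F5.
  - 5 is quenched with i-PrOBpin to give 2-methoxy-4-methylphenyl pinacol boronate F6.
  - F5 is lithiated with retention (s-BuLi, TMEDA, cyclopentyl methyl ether, −60 °C) and trapped with F6. The 1,2-metallate shift (aryl migration, inversion at carbon) gives the (S)-tertiary benzylic boronic ester F7.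
  - Protodeboronation with retention (TBAF·3H2O, toluene, 45 °C) gives 6.

**Step 1.**
- Failure modes: enzyme supply, emulsions or incomplete conversion on scale, or ee below what both stereocentres of 11 need.
- Fallback (kinetic resolution in place of asymmetric reduction). It sets out from 1 and comes back at 2.
  - NaBH4 in MeOH gives racemic sulcatol F8.
  - Candida antarctica lipase B with vinyl acetate in hexane at 30 °C acylates the (R)-enantiomer to (R)-sulcatyl acetate F9. The unreacted (S)-sulcatol F10 is removed by chromatography.
  - K2CO3 in MeOH converts F9 into 2.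

## Further compounds
F1 | step 5 | (S)-curcuphenol methoxymethyl ether | CC(C)=CCC[C@H](C)c1ccc(C)cc1OCOC
F2 | step 5 | 2-{2-(methoxymethoxy)-6-methyl-3-[(2S)-6-methylhept-5-en-2-yl]phenyl}-4,4,5,5-tetramethyl-1,3,2-dioxaborolane | CC(C)=CCC[C@H](C)c1ccc(C)c(B2OC(C)(C)C(C)(C)O2)c1OCOC
F3 | step 5 | 4-bromo-5-methyl-2-[(2S)-6-methylhept-5-en-2-yl]phenol (4-bromocurcuphenol) | CC(C)=CCC[C@H](C)c1cc(Br)c(C)cc1O
F4 | step 5 | target biaryl with the ring B hydroxyl as its methoxymethyl ether | CC(C)=CCC[C@H](C)c1cc(-c2c(C)ccc([C@@H](C)CCC=C(C)C)c2OCOC)c(C)cc1O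
F5 | step 3 | (R)-6-methylhept-5-en-2-yl 2,4,6-triisopropylbenzoate | CC(C)=CCC[C@@H](C)OC(=O)c1c(C(C)C)cc(C(C)C)cc1C(C)C
F6 | step 3 | 2-(2-methoxy-4-methylphenyl)-4,4,5,5-tetramethyl-1,3,2-dioxaborolane | COc1cc(C)ccc1B2OC(C)(C)C(C)(C)O2
F7 | step 3 | (S)-2-[2-(2-methoxy-4-methylphenyl)-6-methylhept-5-en-2-yl]-4,4,5,5-tetramethyl-1,3,2-dioxaborolane | CC(C)=CCC[C@](B2OC(C)(C)C(C)(C)O2)(C)c1ccc(C)cc1OC
F8 | step 1 | racemic 6-methylhept-5-en-2-ol | CC(C)=CCCC(C)O
F9 | step 1 | (R)-6-methylhept-5-en-2-yl acetate | CC(C)=CCC[C@@H](C)OC(C)=O
F10 | step 1 | (S)-6-methylhept-5-en-2-ol | CC(C)=CCC[C@H](C)O
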